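## Retrosynthetic overview

- Ring C is closed last through the O1–C2 bond: a ring-A ortho-phenol adds intramolecularly (oxa-Michael) to an α-aryl vinyl ketone, and catalyst-controlled protonation of the resulting enol(ate) sets C3 as S.
- The free tetraphenolic enone comes from its tetrasilyl ether by global desilylation. The enone C3–C4 bond comes from 1,2-addition of a ring-B α-styrenyl lithium (Shapiro reaction) to persilylated 2,4,6-trihydroxybenzaldehyde, followed by alcohol oxidation.
- The ring-B fragment is an 8-acetyl-2,2-dimethyl-2H-chromene. Its pyran ring is formed first, by propargyl ether Claisen rearrangement and electrocyclisation on 4-O-silylated 2',4'-dihydroxyacetophenone, which places the pyran oxygen ortho to the future C3 attachment.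
- Order of ring formation: pyran ring on ring B (step 3), then ring C (step 9). The benzene rings A and B are bought.

Assumption: the SMILES is read as (3S)-licoisoflavanone (C3 = S); the facial sense of the new step cannot be predicted with certainty, so the quinidine-derived catalyst is written and its quinine-derived pseudoenantiomer is the direct substitute if the first run gives the (3R)-product.

## Route

Step 1
Reactants: 1 2',4'-dihydroxyacetophenone; 2 triisopropylsilyl chloride
Product: 3 1-[2-hydroxy-4-(triisopropylsilyloxy)phenyl]ethan-1-one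
Conditions: TIPSCl (1.05 equiv), imidazole, CH2Cl2, 0 °C → rt
Reagents that add atoms: triisopropylsilyl chloride, CC(C)[Si](Cl)(C(C)C)C(C)C
Why: Chemoselective phenol silylation; the 4-OH is free and more acidic, whereas the 2-OH is held in the hydrogen bond to the acetyl group and does not react with one equivalent of the bulky chloride.

Step 2
Reactants: 3 1-[2-hydroxy-4-(triisopropylsilyloxy)phenyl]ethan-1-one; 4 3-chloro-3-methylbut-1-yne
Product: 5 1-[2-(2-methylbut-3-yn-2-yloxy)-4-(triisopropylsilyloxy)phenyl]ethan-1-one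
Conditions: HC≡CC(Me)2Cl (3 equiv), DBU, CuCl2 (1 mol%), MeCN, 0 °C → rt
Reagents that add atoms: 3-chloro-3-methylbut-1-yne, CC(C)(Cl)C#C
Why: Copper-catalysed O-propargylation of a phenol with a tertiary propargylic chloride (through a copper acetylide/allenylidene); excess electrophile compensates for the hydrogen-bonded, hindered hydroxyl, and the aryl silyl ether tolerates DBU at low temperature.

Step 3
Reactants: 5 1-[2-(2-methylbut-3-yn-2-yloxy)-4-(triisopropylsilyloxy)phenyl]ethan-1-one
Product: 8 1-[2,2-dimethyl-5-(triisopropylsilyloxy)-2H-chromen-8-yl]ethan-1-one, via allenylphenol 6 (not isolated), via quinone methide 7 (not isolated)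
Conditions: o-xylene, 140 °C
Reagents that add atoms: none
Why: Aryl propargyl ether Claisen rearrangement to C3 (the only free ortho position) gives allenylphenol 6, whose 1,5-hydrogen shift gives quinone methide 7 and 6π-oxa-electrocyclisation closes the 2,2-dimethyl-2H-chromene with its oxygen ortho to the acetyl group.

Step 4
Reactants: 8 1-[2,2-dimethyl-5-(triisopropylsilyloxy)-2H-chromen-8-yl]ethan-1-one; 9 2,4,6-triisopropylbenzenesulfonohydrazide
Product: 10 N'-{1-[2,2-dimethyl-5-(triisopropylsilyloxy)-2H-chromen-8-yl]ethylidene}-2,4,6-triisopropylbenzenesulfonohydrazide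
Conditions: TrisNHNH2 (1.1 equiv), MeOH/THF, cat. HCl, rt
Reagents that add atoms: 2,4,6-triisopropylbenzenesulfonohydrazide, CC(C)c1cc(C(C)C)c(S(=O)(=O)NN)c(C(C)C)c1
Why: Acid-catalysed hydrazone formation from a methyl ketone gives the Shapiro precursor; the chromene and the aryl silyl ether are stable to catalytic acid at room temperature.

Step 5
Reactants: 11 2,4,6-trihydroxybenzaldehyde; 12 tert-butyldimethylsilyl chloride
Product: 13 2,4,6-tris(tert-butyldimethylsilyloxy)benzaldehyde
Conditions: TBSCl (3.6 equiv), imidazole, DMF, rt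
Reagents that add atoms: tert-butyldimethylsilyl chloride, CC(C)(C)[Si](C)(C)Cl
Why: Exhaustive phenol silylation (imidazole/DMF is strong enough for the two chelated ortho-hydroxyls) gives a non-enolisable aldehyde with no acidic protons for the organolithium step.

Step 6
Reactants: 10 N'-{1-[2,2-dimethyl-5-(triisopropylsilyloxy)-2H-chromen-8-yl]ethylidene}-2,4,6-triisopropylbenzenesulfonohydrazide; 13 2,4,6-tris(tert-butyldimethylsilyloxy)benzaldehyde
Product: 15 rac-2-[2,2-dimethyl-5-(triisopropylsilyloxy)-2H-chromen-8-yl]-1-[2,4,6-tris(tert-butyldimethylsilyloxy)phenyl]prop-2-en-1-ol, via vinyllithium 14 (not isolated)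
Conditions: 10 (1.2 equiv), n-BuLi (2.5 equiv), THF, −78 → 0 °C; then 13, −78 °C; AcOH/THF quench at −78 °C
Reagents that add atoms: none
Why: Shapiro reaction; double deprotonation of the trisylhydrazone and loss of sulfinate and N2 on warming give α-styrenyl lithium 14, which adds 1,2 to the aldehyde; the cold acidic quench prevents O-to-O silyl migration in the alkoxide, and the racemic carbinol centre is erased in step 7.

Step 7
Reactants: 15 rac-2-[2,2-dimethyl-5-(triisopropylsilyloxy)-2H-chromen-8-yl]-1-[2,4,6-tris(tert-butyldimethylsilyloxy)phenyl]prop-2-en-1-ol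
Product: 16 2-[2,2-dimethyl-5-(triisopropylsilyloxy)-2H-chromen-8-yl]-1-[2,4,6-tris(tert-butyldimethylsilyloxy)phenyl]prop-2-en-1-one
Conditions: Dess–Martin periodinane (1.5 equiv), pyridine, CH2Cl2, 0 °C → rt
Reagents that add atoms: none
Why: Dess–Martin oxidation of a doubly activated (benzylic and allylic) secondary alcohol; pyridine buffering protects the acid-labile electron-rich carbinol, and the chromene alkene and silyl ethers are untouched.

Step 8
Reactants: 16 2-[2,2-dimethyl-5-(triisopropylsilyloxy)-2H-chromen-8-yl]-1-[2,4,6-tris(tert-butyldimethylsilyloxy)phenyl]prop-2-en-1-one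
Product: 17 2-(5-hydroxy-2,2-dimethyl-2H-chromen-8-yl)-1-(2,4,6-trihydroxyphenyl)prop-2-en-1-one
Conditions: HF·pyridine, THF, 0 °C → rt; pH 5 buffer work-up, no base; stored cold and used promptly
Reagents that add atoms: none
Why: Fluoride cleavage of all four aryl silyl ethers in an acidic medium; 6-endo closure of a carbonyl-chelated phenol onto the enone needs base catalysis, so the open enone should survive as long as base is excluded.

Step 9
Reactants: 17 2-(5-hydroxy-2,2-dimethyl-2H-chromen-8-yl)-1-(2,4,6-trihydroxyphenyl)prop-2-en-1-one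
Product: 19 (3S)-5,7-dihydroxy-3-(5-hydroxy-2,2-dimethyl-2H-chromen-8-yl)-2,3-dihydro-4H-chromen-4-one, via enol tautomer 18 (not isolated)
Conditions: 3-[3,5-bis(trifluoromethyl)anilino]-4-[(9-deoxy-epi-quinidin-9-yl)amino]cyclobut-3-ene-1,2-dione (10 mol%), PhMe/THF 5:1 (0.02 M), −30 °C; AcOH quench, direct chromatography
Reagents that add atoms: none
Why: Proposed new method: a catalytic tandem 6-endo-trig oxa-Michael addition/enantioselective protonation, in which the quinuclidine nitrogen activates one of the two equivalent ortho-hydroxyls of ring A while the squaramide N–H bonds bind the enone carbonyl, O1–C2 bond formation (which itself creates no stereocentre) gives squaramide-bound enol(ate) 18 in a tight ion pair with the quinuclidinium ion, and that ion delivers its proton to one face of C3 to set the S centre (the ortho-oxygenated ring B is twisted out of the enolate plane and differentiates the faces, and the acidic phenols buffer the weakly basic catalyst so that the product should not racemise at −30 °C); the closest known reaction types are amine–thiourea or squaramide-catalysed oxa-Michael cyclisations of 2'-hydroxychalcone-type substrates to flavanones, bifunctional-base-catalysed thia-Michael addition/enantioselective protonation of α-substituted acrylic acceptors, and palladium-catalysed decarboxylative enantioselective protonation to isoflavanones, none of which joins phenol conjugate addition to protonation control at C3.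

## Compound list

1 | 2',4'-dihydroxyacetophenone | CC(=O)c1ccc(O)cc1O | starting material
2 | triisopropylsilyl chloride | CC(C)[Si](Cl)(C(C)C)C(C)C | starting material
3 | 1-[2-hydroxy-4-(triisopropylsilyloxy)phenyl]ethan-1-one | CC(=O)c1ccc(O[Si](C(C)C)(C(C)C)C(C)C)cc1O | intermediate
4 | 3-chloro-3-methylbut-1-yne | CC(C)(Cl)C#C | starting material
5 | 1-[2-(2-methylbut-3-yn-2-yloxy)-4-(triisopropylsilyloxy)phenyl]ethan-1-one | CC(=O)c1ccc(O[Si](C(C)C)(C(C)C)C(C)C)cc1OC(C)(C)C#C | intermediate
6 | 1-[2-hydroxy-3-(3-methylbuta-1,2-dien-1-yl)-4-(triisopropylsilyloxy)phenyl]ethan-1-one (allenylphenol) | CC(=O)c1ccc(O[Si](C(C)C)(C(C)C)C(C)C)c(C=C=C(C)C)c1O | intermediate (not isolated)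
7 | 2-acetyl-6-(3-methylbut-2-en-1-ylidene)-5-(triisopropylsilyloxy)cyclohexa-2,4-dien-1-one (quinone methide) | CC(=O)C1=CC=C(O[Si](C(C)C)(C(C)C)C(C)C)C(=CC=C(C)C)C1=O | intermediate (not isolated)
8 | 1-[2,2-dimethyl-5-(triisopropylsilyloxy)-2H-chromen-8-yl]ethan-1-one | CC(=O)c1ccc(O[Si](C(C)C)(C(C)C)C(C)C)c2C=CC(C)(C)Oc12 | intermediate
9 | 2,4,6-triisopropylbenzenesulfonohydrazide | CC(C)c1cc(C(C)C)c(S(=O)(=O)NN)c(C(C)C)c1 | starting material
10 | N'-{1-[2,2-dimethyl-5-(triisopropylsilyloxy)-2H-chromen-8-yl]ethylidene}-2,4,6-triisopropylbenzenesulfonohydrazide | CC(=NNS(=O)(=O)c1c(C(C)C)cc(C(C)C)cc1C(C)C)c1ccc(O[Si](C(C)C)(C(C)C)C(C)C)c2C=CC(C)(C)Oc12 | intermediate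
11 | 2,4,6-trihydroxybenzaldehyde | O=Cc1c(O)cc(O)cc1O | starting material
12 | tert-butyldimethylsilyl chloride | CC(C)(C)[Si](C)(C)Cl | starting material
13 | 2,4,6-tris(tert-butyldimethylsilyloxy)benzaldehyde | O=Cc1c(O[Si](C)(C)C(C)(C)C)cc(O[Si](C)(C)C(C)(C)C)cc1O[Si](C)(C)C(C)(C)C | intermediate
14 | {1-[2,2-dimethyl-5-(triisopropylsilyloxy)-2H-chromen-8-yl]ethenyl}lithium | [Li]C(=C)c1ccc(O[Si](C(C)C)(C(C)C)C(C)C)c2C=CC(C)(C)Oc12 | intermediate (not isolated)
15 | rac-2-[2,2-dimethyl-5-(triisopropylsilyloxy)-2H-chromen-8-yl]-1-[2,4,6-tris(tert-butyldimethylsilyloxy)phenyl]prop-2-en-1-ol | C=C(C(O)c1c(O[Si](C)(C)C(C)(C)C)cc(O[Si](C)(C)C(C)(C)C)cc1O[Si](C)(C)C(C)(C)C)c1ccc(O[Si](C(C)C)(C(C)C)C(C)C)c2C=CC(C)(C)Oc12 | intermediate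
16 | 2-[2,2-dimethyl-5-(triisopropylsilyloxy)-2H-chromen-8-yl]-1-[2,4,6-tris(tert-butyldimethylsilyloxy)phenyl]prop-2-en-1-one | C=C(C(=O)c1c(O[Si](C)(C)C(C)(C)C)cc(O[Si](C)(C)C(C)(C)C)cc1O[Si](C)(C)C(C)(C)C)c1ccc(O[Si](C(C)C)(C(C)C)C(C)C)c2C=CC(C)(C)Oc12 | intermediate
17 | 2-(5-hydroxy-2,2-dimethyl-2H-chromen-8-yl)-1-(2,4,6-trihydroxyphenyl)prop-2-en-1-one | C=C(C(=O)c1c(O)cc(O)cc1O)c1ccc(O)c2C=CC(C)(C)Oc12 | intermediate
18 | 3-(5-hydroxy-2,2-dimethyl-2H-chromen-8-yl)-2H-chromene-4,5,7-triol (enol tautomer, catalyst-bound) | CC1(C)C=Cc2c(O)ccc(C3=C(O)c4c(O)cc(O)cc4OC3)c2O1 | intermediate (not isolated)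
19 | (3S)-5,7-dihydroxy-3-(5-hydroxy-2,2-dimethyl-2H-chromen-8-yl)-2,3-dihydro-4H-chromen-4-one | CC1(C)C=Cc2c(O)ccc([C@H]3COc4cc(O)cc(O)c4C3=O)c2O1 | target

## Step count and risk

Total step count: 9.
Longest linear sequence: 8 steps (steps 1–4 and 6–9, from 1); step 5 is the one-step side branch.

The three steps most likely to fail:

**Step 9 (the proposed new step).** The enantioselectivity of the protonation is unproven, the several free phenols can act as competing achiral proton sources, and a racemic background cyclisation of 17 would erode the ee. The fallback sets out from 17 and uses only known chemistry. Catalytic Et3N in EtOH at rt closes ring C without stereocontrol (the classical base-mediated isoflavanone closure of an α-methylene deoxybenzoin) to give rac-5,7-dihydroxy-3-(5-hydroxy-2,2-dimethyl-2H-chromen-8-yl)-2,3-dihydro-4H-chromen-4-one F1. Preparative chiral supercritical-fluid chromatography on an amylose tris(3,5-dimethylphenylcarbamate) phase then delivers 19, where the fallback rejoins the route. The separated (3R)-5,7-dihydroxy-3-(5-hydroxy-2,2-dimethyl-2H-chromen-8-yl)-2,3-dihydro-4H-chromen-4-one F2 is re-racemised to F1 with Et3N in MeOH and recycled.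

**Step 6.** The aldehyde 13 is flanked by two silyloxy groups, so addition may be slow, and the lithium alkoxide can suffer silyl migration. The fallback sets out from 8 and replaces the organolithium with an organochromium reagent. Enolisation with KN(SiMe3)2 and trapping with PhNTf2 in THF at −78 °C gives 1-[2,2-dimethyl-5-(triisopropylsilyloxy)-2H-chromen-8-yl]ethenyl trifluoromethanesulfonate F3. F3 is coupled with 13 under Nozaki–Hiyama–Kishi conditions (CrCl2, NiCl2 (2 mol%), DMF, rt); the chromium alkoxide is not basic enough to move silyl groups, and the fallback rejoins the route at 15.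

**Step 2.** The hydroxyl to be alkylated is hydrogen-bonded to the acetyl group and hindered, and the electrophile is tertiary, so conversion may be poor. The fallback sets out from 1 and builds the pyran ring by C-prenylation and oxidative cyclisation instead of the propargyl ether Claisen sequence. 1-Bromo-3-methylbut-2-ene in aqueous KOH prenylates C3 (between the two hydroxyls; modest yield, regioisomers removed by chromatography) to give 1-[2,4-dihydroxy-3-(3-methylbut-2-en-1-yl)phenyl]ethan-1-one F4. TIPSCl/imidazole silylates the free 4-OH to give 1-[2-hydroxy-3-(3-methylbut-2-en-1-yl)-4-(triisopropylsilyloxy)phenyl]ethan-1-one F5. DDQ in toluene at 80 °C then abstracts the benzylic hydride to form quinone methide 7, which electrocyclises onto the only free phenol; the fallback rejoins the route at 8.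

Further compounds
F1 | step 9 | rac-5,7-dihydroxy-3-(5-hydroxy-2,2-dimethyl-2H-chromen-8-yl)-2,3-dihydro-4H-chromen-4-one | CC1(C)C=Cc2c(O)ccc(C3COc4cc(O)cc(O)c4C3=O)c2O1
F2 | step 9 | (3R)-5,7-dihydroxy-3-(5-hydroxy-2,2-dimethyl-2H-chromen-8-yl)-2,3-dihydro-4H-chromen-4-one | CC1(C)C=Cc2c(O)ccc([C@@H]3COc4cc(O)cc(O)c4C3=O)c2O1
F3 | step 6 | 1-[2,2-dimethyl-5-(triisopropylsilyloxy)-2H-chromen-8-yl]ethenyl trifluoromethanesulfonate | C=C(OS(=O)(=O)C(F)(F)F)c1ccc(O[Si](C(C)C)(C(C)C)C(C)C)c2C=CC(C)(C)Oc12
F4 | step 2 | 1-[2,4-dihydroxy-3-(3-methylbut-2-en-1-yl)phenyl]ethan-1-one | CC(=O)c1ccc(O)c(CC=C(C)C)c1O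
F5 | step 2 | 1-[2-hydroxy-3-(3-methylbut-2-en-1-yl)-4-(triisopropylsilyloxy)phenyl]ethan-1-one | CC(=O)c1ccc(O[Si](C(C)C)(C(C)C)C(C)C)c(CC=C(C)C)c1O
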